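**Retrosynthetic overview**
- Both maleic anhydride rings are made last and together: a nickel-catalysed double carboxylation of each alkyne of an acyclic 1,5-diyne takes up four CO2, and the acid work-up closes both anhydrides and removes the TBS ether and the dimethyl ketal.
- The diyne comes from SN2 alkynylation of a β-branched primary triflate with lithiated TBS-propargyl ether.
- The triflate's alcohol comes from glycol cleavage and reduction of a 3-alkynyl-1,2-diol, itself made by C3-selective, invertive alkynylalane opening of a Sharpless epoxy alcohol; this sets the only stereocentre.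
- The alkyne carrying the masked 2-oxohexyl chain comes in one step from trimethyl orthovalerate and propargyl bromide.
- Ring order: no ring is present until the final step; both form in that one operation.

Assumption: the target is isolated as the open hydroxymethyl bis-anhydride drawn (not its butenolide-acid ring-chain isomer), so the deprotected hydroxy tetra-acid is taken to close to it on acidic work-up and evaporation.

**Step 1**
Reactants: 1 trimethyl orthovalerate; 2 propargyl bromide
Product: 4 4,4-dimethoxyoct-1-yne, via allenylaluminium sesquibromide 3 (not isolated)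
Conditions: 2, Al powder, HgCl2 (cat.), Et2O, reflux; then 1, −78 → 0 °C; cold aq. NaOH
Reagents that add atoms: none
Why: Bodroux–Chichibabin-type orthoester substitution: the Lewis-acidic allenylaluminium ionises one methoxy group and attacks the dialkoxycarbenium ion through its γ-carbon (SE2′), giving the propargyl ketal as in the classical orthoformate to 3-butynal acetal preparation; no stereocentre.

**Step 2**
Reactants: 5 (E)-oct-2-en-1-ol
Product: 6 [(2S,3S)-3-pentyloxiran-2-yl]methanol
Conditions: Ti(OiPr)4 (5 mol%), L-(+)-DET (6 mol%), TBHP, 4 Å MS, CH2Cl2, −20 °C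
Reagents that add atoms: tert-butyl hydroperoxide, CC(C)(C)OO
Why: Sharpless asymmetric epoxidation; the L-(+)-tartrate titanium complex delivers oxygen to the alkene face that gives the (2S,3S)-trans-epoxy alcohol.

**Step 3**
Reactants: 4 4,4-dimethoxyoct-1-yne; 6 [(2S,3S)-3-pentyloxiran-2-yl]methanol
Product: 9 (2R,3S)-3-(4,4-dimethoxyoct-1-yn-1-yl)octane-1,2-diol, via lithium acetylide 7 (not isolated), via diethylalkynylalane 8 (not isolated)
Conditions: 4 (3 eq), n-BuLi, toluene, 0 °C; Et2AlCl, 0 °C; then 6, 0 °C → rt; aq. Rochelle salt (excess 4 recovered)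
Reagents that add atoms: none
Why: Hydroxyl-directed C3-selective opening of a 2,3-epoxy alcohol by a diethylalkynylalane (aluminium alkoxide chelate, SN2); inversion at C3 sets the target stereocentre, and C2 is sacrificed in the next step.

**Step 4**
Reactants: 9 (2R,3S)-3-(4,4-dimethoxyoct-1-yn-1-yl)octane-1,2-diol
Product: 11 (2S)-2-(4,4-dimethoxyoct-1-yn-1-yl)heptan-1-ol, via aldehyde 10 (not isolated)
Conditions: NaIO4, THF/pH 7 buffer, 0 °C; then NaBH4, 0 °C
Reagents that add atoms: none
Why: Malaprade glycol cleavage followed by in situ borohydride reduction; the epimerisable α-alkynyl aldehyde is reduced cold at neutral pH before it can enolise, so the stereocentre is kept.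

**Step 5**
Reactants: 11 (2S)-2-(4,4-dimethoxyoct-1-yn-1-yl)heptan-1-ol; 12 tert-butyldimethyl(prop-2-yn-1-yloxy)silane
Product: 15 tert-butyl{[(5R)-9,9-dimethoxy-5-pentyltrideca-2,6-diyn-1-yl]oxy}dimethylsilane, via primary triflate 13 (not isolated), via lithium acetylide 14 (not isolated)
Conditions: Tf2O, 2,6-lutidine, CH2Cl2, −78 °C; crude triflate added to 12/n-BuLi, THF–DMPU, −78 → −20 °C
Reagents that add atoms: none
Why: SN2 alkylation of a lithium acetylide by a primary triflate at low temperature; the stereocentre is β to the reacting carbon and is untouched (the descriptor changes from S to R only through CIP priorities).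

**Step 6**
Reactants: 15 tert-butyl{[(5R)-9,9-dimethoxy-5-pentyltrideca-2,6-diyn-1-yl]oxy}dimethylsilane
Product: 18 3-{(2R)-2-[2,5-dioxo-4-(2-oxohexyl)-2,5-dihydrofuran-3-yl]heptyl}-4-(hydroxymethyl)furan-2,5-dione (CNP0537712.2), via bis-maleate tetra-acid 16 (not isolated), via TBS keto bis-anhydride 17 (not isolated)
Conditions: Ni(acac)2(bpy) (20 mol%), Zn (6 eq), MgBr2 (6 eq), 3 Å MS, CO2 (1 atm), DMF, rt; then 3 M HCl, THF, rt; toluene azeotrope
Reagents that add atoms: carbon dioxide, O=C=O; water, O
Why: Proposed new method: each internal alkyne undergoes Ni(0)/CO2 oxidative cyclisation to an oxanickelacyclopentenone, MgBr2-assisted insertion of a second CO2 into the Ni–C(sp2) bond and Zn reduction back to Ni(0) (reductive double carboxylation, the closest known reaction being that of single internal dialkyl alkynes to maleic anhydrides), applied here twice in one molecule; the two-atom tether cannot form a nickelacyclopentadiene, so the alkynes react independently, and aqueous acid then protonates the bis-maleate, both dialkylmaleic acids close spontaneously to the anhydrides (two rings and four C–C bonds in one operation) while the same acid hydrolyses the dimethyl ketal and the primary TBS ether; the stereocentre becomes allylic but sees no base.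

**Compound list**
1 | trimethyl orthovalerate (1,1,1-trimethoxypentane) | CCCCC(OC)(OC)OC | starting material
2 | propargyl bromide (3-bromoprop-1-yne) | BrCC#C | starting material
3 | allenylaluminium sesquibromide (drawn as its allenylaluminium dibromide component) | C=C=C[Al](Br)Br | intermediate
4 | 4,4-dimethoxyoct-1-yne | C#CCC(OC)(OC)CCCC | intermediate
5 | (E)-oct-2-en-1-ol | CCCCC/C=C/CO | starting material
6 | [(2S,3S)-3-pentyloxiran-2-yl]methanol | OC[C@@H]1O[C@H]1CCCCC | intermediate
7 | lithium 4,4-dimethoxyoct-1-yn-1-ide | [Li]C#CCC(OC)(OC)CCCC | intermediate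
8 | diethyl(4,4-dimethoxyoct-1-yn-1-yl)alane | CC[Al](CC)C#CCC(OC)(OC)CCCC | intermediate
9 | (2R,3S)-3-(4,4-dimethoxyoct-1-yn-1-yl)octane-1,2-diol | OC[C@H](O)[C@@H](CCCCC)C#CCC(OC)(OC)CCCC | intermediate
10 | (2S)-2-(4,4-dimethoxyoct-1-yn-1-yl)heptanal | O=C[C@@H](CCCCC)C#CCC(OC)(OC)CCCC | intermediate
11 | (2S)-2-(4,4-dimethoxyoct-1-yn-1-yl)heptan-1-ol | OC[C@@H](CCCCC)C#CCC(OC)(OC)CCCC | intermediate
12 | tert-butyldimethyl(prop-2-yn-1-yloxy)silane | C#CCO[Si](C)(C)C(C)(C)C | starting material
13 | (2S)-2-(4,4-dimethoxyoct-1-yn-1-yl)heptyl trifluoromethanesulfonate | FC(F)(F)S(=O)(=O)OC[C@@H](CCCCC)C#CCC(OC)(OC)CCCC | intermediate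
14 | lithium 3-[(tert-butyldimethylsilyl)oxy]prop-1-yn-1-ide | [Li]C#CCO[Si](C)(C)C(C)(C)C | intermediate
15 | tert-butyl{[(5R)-9,9-dimethoxy-5-pentyltrideca-2,6-diyn-1-yl]oxy}dimethylsilane | CC(C)(C)[Si](C)(C)OCC#CC[C@@H](CCCCC)C#CCC(OC)(OC)CCCC | intermediate
16 | (2Z)-2-{[(tert-butyldimethylsilyl)oxy]methyl}-3-{(2R)-2-[(1Z)-1,2-dicarboxy-4,4-dimethoxyoct-1-en-1-yl]heptyl}but-2-enedioic acid (Zn/Mg tetracarboxylate in the flask, drawn as the free tetra-acid) | CC(C)(C)[Si](C)(C)OC/C(C(O)=O)=C(/C(O)=O)C[C@@H](CCCCC)/C(C(O)=O)=C(/C(O)=O)CC(OC)(OC)CCCC | intermediate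
17 | 3-{[(tert-butyldimethylsilyl)oxy]methyl}-4-{(2R)-2-[2,5-dioxo-4-(2-oxohexyl)-2,5-dihydrofuran-3-yl]heptyl}furan-2,5-dione | CC(C)(C)[Si](C)(C)OCC1=C(C[C@@H](CCCCC)C2=C(CC(=O)CCCC)C(=O)OC2=O)C(=O)OC1=O | intermediate
18 | 3-{(2R)-2-[2,5-dioxo-4-(2-oxohexyl)-2,5-dihydrofuran-3-yl]heptyl}-4-(hydroxymethyl)furan-2,5-dione (CNP0537712.2) | CCCCC[C@H](CC1=C(CO)C(=O)OC1=O)C1=C(CC(=O)CCCC)C(=O)OC1=O | target

**Totals**
Total step count: 6. Longest linear sequence: 5 steps (2 → 3 → 4 → 5 → 6 from 5, or 1 → 3 → 4 → 5 → 6 from 1).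

**Steps most likely to fail**

Step 6 (most at risk). The twofold reductive carboxylation is untested on a diyne of this kind. Likely failures are arrest after one alkyne, β-silyloxy elimination at the propargylic ether, and MgBr2-induced loss of the ketal, which would expose an isomerisable β,γ-ynone. The fallback sets out from 15 and comes back at 17. Compound 15 is treated with Ti(OiPr)4/2 i-PrMgCl (Et2O, −78 → −50 °C) to form a titanacyclopropene at each alkyne; each takes up one CO2, and iodinolysis gives the bis-iodo acid (2Z)-2-{(2R)-2-[(1Z)-1-carboxy-2-iodo-4,4-dimethoxyoct-1-en-1-yl]heptyl}-4-[(tert-butyldimethylsilyl)oxy]-3-iodobut-2-enoic acid F1 (one regioisomer drawn; the others converge on the same product). A double palladium cyclocarbonylation (Pd(OAc)2/PPh3, CO 1 atm, NaOAc, MeCN, 50 °C; the acyl-palladium is trapped by the cis carboxylate) then closes both rings at once to the fully protected bis-anhydride 3-{[(tert-butyldimethylsilyl)oxy]methyl}-4-{(2R)-2-[4-(2,2-dimethoxyhexyl)-2,5-dioxo-2,5-dihydrofuran-3-yl]heptyl}furan-2,5-dione F2. The same 3 M HCl/THF treatment takes F2 through 17 to 18.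

Step 3. The alane is Lewis acidic toward the acyclic dimethyl ketal, and some C2 attack on the epoxide is possible. The fallback sets out from 5 (with 4) and comes back at 11 through 10. Compound 5 is converted with ClP(O)(OEt)2, pyridine and DMAP into (E)-oct-2-en-1-yl diethyl phosphate F3. A copper/chiral NHC-catalysed, γ-selective enantioselective allylic alkynylation with the terminal alkyne 4 (CuCl, chiral imidazolinium salt, LiOt-Bu; catalyst enantiomer chosen for the R product, ee on the E-phosphate to be checked) gives the skipped enyne (3R)-7,7-dimethoxy-3-pentylundec-1-en-4-yne F4. Ozonolysis of the terminal alkene (O3, CH2Cl2/MeOH, −78 °C, Sudan III end-point) with NaBH4 work-up gives 10 and, in the same pot, 11.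

Step 5. E2 elimination of the β-branched triflate, whose β-hydrogen is propargylic, would give the conjugated enyne. The fallback sets out from 11 and comes back at 15. Compound 11 is converted with I2, PPh3 and imidazole (CH2Cl2, 0 °C) into (2S)-2-(4,4-dimethoxyoct-1-yn-1-yl)-1-iodoheptane F5. This is joined to 12 by a Pd/NHC-catalysed Sonogashira-type coupling of the unactivated primary alkyl iodide ([(π-allyl)PdCl]2, IAd·HCl, CuI, Cs2CO3, DMF/Et2O, 45 °C) to give 15; the carbonate base replaces the strongly basic acetylide.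

**Further compounds**
F1 | step 6 | (2Z)-2-{(2R)-2-[(1Z)-1-carboxy-2-iodo-4,4-dimethoxyoct-1-en-1-yl]heptyl}-4-[(tert-butyldimethylsilyl)oxy]-3-iodobut-2-enoic acid | CC(C)(C)[Si](C)(C)OC/C(I)=C(/C(O)=O)C[C@@H](CCCCC)/C(C(O)=O)=C(/I)CC(OC)(OC)CCCC
F2 | step 6 | 3-{[(tert-butyldimethylsilyl)oxy]methyl}-4-{(2R)-2-[4-(2,2-dimethoxyhexyl)-2,5-dioxo-2,5-dihydrofuran-3-yl]heptyl}furan-2,5-dione | CC(C)(C)[Si](C)(C)OCC1=C(C[C@@H](CCCCC)C2=C(CC(OC)(OC)CCCC)C(=O)OC2=O)C(=O)OC1=O
F3 | step 3 | (E)-oct-2-en-1-yl diethyl phosphate | CCCCC/C=C/COP(=O)(OCC)OCC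
F4 | step 3 | (3R)-7,7-dimethoxy-3-pentylundec-1-en-4-yne | C=C[C@@H](CCCCC)C#CCC(OC)(OC)CCCC
F5 | step 5 | (2S)-2-(4,4-dimethoxyoct-1-yn-1-yl)-1-iodoheptane | IC[C@@H](CCCCC)C#CCC(OC)(OC)CCCC
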